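## Retrosynthetic overview

1. Aristophenone A (19) comes from tris-allyl compound 18 by one palladium-catalysed deallylation; the C7 prenyl group comes from the C7 aldehyde of 15 by two Wittig reactions.
2. Bicyclic aldehyde 15 comes from aryl allyl ether 12 by an enantioselective O-to-C allyl transposition (C1–C8 bond) followed by Michael ring closure (C5–C6 bond); the ether oxygen ends as the C9 ketone.
3. Key bond: the aryl O–CH2 ether bond of 12 (carbon–oxygen), made by Mitsunobu etherification of the para-hydroxyl of diprenyl acylphloroglucinol 8 with hydroxy enal 11.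
4. 8 comes from phloroglucinol and 3,4-bis(allyloxy)benzonitrile (Hoesch acylation, then C-prenylation); 11 comes from diethyl isopropylidenemalonate.
5. Ring order: the purchased phloroglucinol ring becomes the trione ring (ring A) on dearomatization; the cyclohexanone ring (ring B) is closed last, in the same operation.

Assumption: the target is treated as the enol tautomer of the given SMILES (2-oxo, 4-hydroxy), its bicyclo[3.3.1]nonane numbering (C1–C9) is used for all bicyclic compounds, and because the sense of induction in step 7 cannot be predicted the cinchonidine-derived catalyst is written, its cinchonine-derived pseudoenantiomer being used if the opposite series forms.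

## Route

Step 1
Reactants: 1 3,4-dihydroxybenzonitrile; 2 allyl bromide (2.4 equiv)
Product: 3 3,4-bis(allyloxy)benzonitrile
Conditions: K2CO3, DMF, 60 °C
Reagents that add atoms: none
Why: Williamson ether synthesis; the nitrile-activated catechol is fully O-allylated under carbonate, and allyl ethers are chosen because they withstand the later acid, base and ylide steps and leave at the end under neutral palladium catalysis.

Step 2
Reactants: 3 3,4-bis(allyloxy)benzonitrile; 4 phloroglucinol
Product: 6 3',4'-di-O-allylmaclurin, via ketiminium chloride 5 (not isolated)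
Conditions: ZnCl2, HCl (g), Et2O, 0 °C → rt; then H2O, 100 °C
Reagents that add atoms: water, O
Why: Houben–Hoesch acylation; the HCl/ZnCl2-activated nitrile attacks the very electron-rich phloroglucinol once (the ketiminium salt deactivates the ring), hot water hydrolyses the ketiminium to the ketone, and aryl allyl ethers tolerate ethereal HCl at 0 °C.

Step 3
Reactants: 6 3',4'-di-O-allylmaclurin; 7 prenyl bromide (2.1 equiv)
Product: 8 3,5-diprenyl-3',4'-di-O-allylmaclurin
Conditions: 10% aq. KOH, 0 °C
Reagents that add atoms: none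
Why: Carbon alkylation (C-prenylation) of the acylphloroglucinol polyanion in water, where solvation of the oxygens steers prenyl bromide to the two free ring carbons; mono- and triprenylated by-products are removed by chromatography.

Step 4
Reactants: 9 diethyl isopropylidenemalonate
Product: 10 2-(propan-2-ylidene)propane-1,3-diol
Conditions: iBu2AlH (4.5 equiv), CH2Cl2, −78 → 0 °C; aq. potassium sodium tartrate
Reagents that add atoms: none
Why: 1,2-Reduction of both conjugated esters by the aluminium hydride at low temperature, without conjugate reduction of the tetrasubstituted alkene, gives the bis-allylic diol.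

Step 5
Reactants: 10 2-(propan-2-ylidene)propane-1,3-diol
Product: 11 2-(hydroxymethyl)-3-methylbut-2-enal
Conditions: MnO2 (10 equiv), CH2Cl2, rt
Reagents that add atoms: none
Why: Allylic oxidation with MnO2 stops after one hydroxyl because the enal formed makes the remaining CH2OH part of an electron-poor allylic system that is oxidised much more slowly.

Step 6
Reactants: 8 3,5-diprenyl-3',4'-di-O-allylmaclurin; 11 2-(hydroxymethyl)-3-methylbut-2-enal
Product: 12 aryl 2-formyl-3-methylbut-2-enyl ether (ether at the para-oxygen of 8)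
Conditions: PPh3, diisopropyl azodicarboxylate (DIAD), THF, 0 °C
Reagents that add atoms: none
Why: Mitsunobu etherification (SN2 on the primary allylic alkoxyphosphonium ion); the para-hydroxyl is the most acidic and the only one not tied up in a hydrogen bond to the ketone, so it alone is alkylated, and this aryl O–CH2 bond places the three-carbon bridge on the oxygen that becomes the C9 ketone.

Step 7
Reactants: 12 aryl 2-formyl-3-methylbut-2-enyl ether; 2 allyl bromide (1.5 equiv, added after the cascade)
Product: 15 O-allyl bicyclic aldehyde, via dienone enal 13 (not isolated), via bicyclic enolate aldehyde 14 (not isolated)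
Conditions: N-(9-anthracenylmethyl)cinchonidinium chloride (10 mol %), CsOH·H2O (1.1 equiv), toluene/CH2Cl2 7:3, −40 → −20 °C; then allyl bromide, 0 °C → rt
Reagents that add atoms: none
Why: Proposed new method: a catalytic enantioselective desymmetrizing O-to-C allyl transposition–Michael cascade, in which the chiral ammonium phenoxide of 12 attacks the tethered β,β-dimethyl enal carbon through a six-membered Claisen-like chair, the resulting enolate expels the ring oxygen (E1cB) to give 13 with the C1–C8 bond between two fully substituted carbons, the trione enolate closes ring B by Michael addition of C5 to the new acrolein CH2 (14), C7 equilibrates to the equatorial (exo) aldehyde and the enolate is O-allylated at the less hindered O4 (any O2-allyl regioisomer converges in step 10); ion pairing at the phenoxide plus hydrogen bonding of the catalyst hydroxyl to the formyl group decides which of the two prenyl-bearing ring carbons (enantiotopic towards the tethered enal) bonds, which sets C1, while C5 follows from the geometry of the bridge; the closest known reaction types are the chiral phase-transfer-catalysed intermolecular alkylative dearomatization–annulation of acylphloroglucinols and catalytic asymmetric dearomative Claisen rearrangements of aryl allyl ethers.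

Step 8
Reactants: 15 O-allyl bicyclic aldehyde
Product: 17 homologated aldehyde (C7–CH2–CHO), via methoxyvinyl compound 16 (not isolated)
Conditions: Ph3P(CH2OMe)Cl, KN(SiMe3)2, THF, −78 → 0 °C; then 2 M aq. HCl, THF, rt
Reagents that add atoms: (methoxymethyl)triphenylphosphonium chloride, COC[P+](c1ccccc1)(c1ccccc1)c1ccccc1.[Cl-]; water, O
Why: Wittig methoxymethylenation then enol ether hydrolysis (one-carbon homologation); the aldehyde is the only unhindered carbonyl (C9 lies between two quaternary carbons, the others belong to the vinylogous ester), the simple enol ether hydrolyses far faster than the vinylogous allyl ester or the prenyl groups react, and C7 keeps its equatorial substituent.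

Step 9
Reactants: 17 homologated aldehyde
Product: 18 tri-O-allyl aristophenone A
Conditions: Ph3P(iPr)I, KN(SiMe3)2, THF, −78 °C → rt
Reagents that add atoms: isopropyltriphenylphosphonium iodide, CC(C)[P+](c1ccccc1)(c1ccccc1)c1ccccc1.[I-]
Why: Wittig olefination of the unhindered CH2CHO aldehyde with the isopropylidene ylide completes the third prenyl group without touching the hindered ketones or any stereocenter.

Step 10
Reactants: 18 tri-O-allyl aristophenone A
Product: 19 aristophenone A
Conditions: Pd(PPh3)4 (5 mol %), morpholine (15 equiv), THF, rt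
Reagents that add atoms: none
Why: Tsuji–Trost deallylation; zerovalent palladium ionises the allyl vinylogous ester and the two aryl allyl ethers (good leaving groups) and the π-allyl complexes are trapped by excess morpholine under neutral conditions that leave prenyl groups, enol and catechol intact.

## Compound list

1 | 3,4-dihydroxybenzonitrile | N#Cc1ccc(O)c(O)c1 | starting material
2 | allyl bromide (3-bromoprop-1-ene) | C=CCBr | starting material
3 | 3,4-bis(allyloxy)benzonitrile | N#Cc1ccc(OCC=C)c(OCC=C)c1 | intermediate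
4 | phloroglucinol (benzene-1,3,5-triol) | Oc1cc(O)cc(O)c1 | starting material
5 | [3,4-bis(allyloxy)phenyl](2,4,6-trihydroxyphenyl)methaniminium chloride (not isolated) | [NH2+]=C(c1ccc(OCC=C)c(OCC=C)c1)c1c(O)cc(O)cc1O.[Cl-] | intermediate
6 | [3,4-bis(allyloxy)phenyl](2,4,6-trihydroxyphenyl)methanone (3',4'-di-O-allylmaclurin) | O=C(c1ccc(OCC=C)c(OCC=C)c1)c1c(O)cc(O)cc1O | intermediate
7 | prenyl bromide (1-bromo-3-methylbut-2-ene) | CC(C)=CCBr | starting material
8 | [3,4-bis(allyloxy)phenyl][2,4,6-trihydroxy-3,5-bis(3-methylbut-2-en-1-yl)phenyl]methanone | O=C(c1ccc(OCC=C)c(OCC=C)c1)c1c(O)c(CC=C(C)C)c(O)c(CC=C(C)C)c1O | intermediate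
9 | diethyl isopropylidenemalonate (diethyl 2-(propan-2-ylidene)propanedioate) | CCOC(=O)C(=C(C)C)C(=O)OCC | starting material
10 | 2-(propan-2-ylidene)propane-1,3-diol | CC(C)=C(CO)CO | intermediate
11 | 2-(hydroxymethyl)-3-methylbut-2-enal | CC(C)=C(CO)C=O | intermediate
12 | [3,4-bis(allyloxy)phenyl]{4-[(2-formyl-3-methylbut-2-en-1-yl)oxy]-2,6-dihydroxy-3,5-bis(3-methylbut-2-en-1-yl)phenyl}methanone | O=C(c1ccc(OCC=C)c(OCC=C)c1)c1c(O)c(CC=C(C)C)c(OCC(C=O)=C(C)C)c(CC=C(C)C)c1O | intermediate
13 | (6S)-2-[3,4-bis(allyloxy)benzoyl]-6-(3-formyl-2-methylbut-3-en-2-yl)-3,5-dihydroxy-4,6-bis(3-methylbut-2-en-1-yl)cyclohexa-2,4-dien-1-one (not isolated; drawn neutral, present as enolate) | OC1=C(CC=C(C)C)C(O)=C(C(=O)c2ccc(OCC=C)c(OCC=C)c2)C(=O)[C@@]1(CC=C(C)C)C(C)(C)C(C=O)=C | intermediate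
14 | (1S,5S,7R)-3-[3,4-bis(allyloxy)benzoyl]-4-hydroxy-8,8-dimethyl-1,5-bis(3-methylbut-2-en-1-yl)-2,9-dioxobicyclo[3.3.1]non-3-ene-7-carbaldehyde (formyl exo; not isolated; drawn neutral, present as enolate) | O=C[C@@H]1C[C@]2(CC=C(C)C)C(=O)[C@@](CC=C(C)C)(C(=O)C(C(=O)c3ccc(OCC=C)c(OCC=C)c3)=C2O)C1(C)C | intermediate
15 | (1S,5S,7R)-4-(allyloxy)-3-[3,4-bis(allyloxy)benzoyl]-8,8-dimethyl-1,5-bis(3-methylbut-2-en-1-yl)-2,9-dioxobicyclo[3.3.1]non-3-ene-7-carbaldehyde (formyl exo) | O=C[C@@H]1C[C@]2(CC=C(C)C)C(=O)[C@@](CC=C(C)C)(C(=O)C(C(=O)c3ccc(OCC=C)c(OCC=C)c3)=C2OCC=C)C1(C)C | intermediate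
16 | (1S,5S,7S)-4-(allyloxy)-3-[3,4-bis(allyloxy)benzoyl]-7-(2-methoxyethenyl)-8,8-dimethyl-1,5-bis(3-methylbut-2-en-1-yl)bicyclo[3.3.1]non-3-ene-2,9-dione (E/Z mixture, side chain exo; not isolated) | COC=C[C@@H]1C[C@]2(CC=C(C)C)C(=O)[C@@](CC=C(C)C)(C(=O)C(C(=O)c3ccc(OCC=C)c(OCC=C)c3)=C2OCC=C)C1(C)C | intermediate
17 | 2-[(1S,5S,7S)-4-(allyloxy)-3-[3,4-bis(allyloxy)benzoyl]-8,8-dimethyl-1,5-bis(3-methylbut-2-en-1-yl)-2,9-dioxobicyclo[3.3.1]non-3-en-7-yl]acetaldehyde (side chain exo, same spatial arrangement as the target) | O=CC[C@@H]1C[C@]2(CC=C(C)C)C(=O)[C@@](CC=C(C)C)(C(=O)C(C(=O)c3ccc(OCC=C)c(OCC=C)c3)=C2OCC=C)C1(C)C | intermediate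
18 | (1S,5S,7R)-4-(allyloxy)-3-[3,4-bis(allyloxy)benzoyl]-8,8-dimethyl-1,5,7-tris(3-methylbut-2-en-1-yl)bicyclo[3.3.1]non-3-ene-2,9-dione | CC(C)=CC[C@@H]1C[C@]2(CC=C(C)C)C(=O)[C@@](CC=C(C)C)(C(=O)C(C(=O)c3ccc(OCC=C)c(OCC=C)c3)=C2OCC=C)C1(C)C | intermediate
19 | aristophenone A, (1S,5S,7R)-3-(3,4-dihydroxybenzoyl)-4-hydroxy-8,8-dimethyl-1,5,7-tris(3-methylbut-2-en-1-yl)bicyclo[3.3.1]non-3-ene-2,9-dione | CC(C)=CC[C@@H]1C[C@]2(CC=C(C)C)C(=O)[C@@](CC=C(C)C)(C(=O)C(C(=O)c3ccc(O)c(O)c3)=C2O)C1(C)C | target

## Step count and risks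

Total: 10 steps. Longest linear sequence: 8 steps (1 → 2 → 3 → 6 → 7 → 8 → 9 → 10).

**Step 7 (the proposed new cascade).** It may give low enantiomeric excess (uncatalysed rearrangement of the caesium salt), lose the aryloxide by β-elimination before carbon–carbon bond formation, or stall at the adamantane-type aldol. The fallback uses known chemistry, sets out from 8 and 11 and returns at 15. Alcohol 11 is converted (CBr4, PPh3, CH2Cl2, 0 °C) into 2-(bromomethyl)-3-methylbut-2-enal F1. With KN(SiMe3)2 in THF (0 → 65 °C), F1 alkylates 8 at a prenylated ring carbon to give the racemic dearomatized mono-adduct 2-[3,4-bis(allyloxy)benzoyl]-6-(2-formyl-3-methylbut-2-en-1-yl)-3,5-dihydroxy-4,6-bis(3-methylbut-2-en-1-yl)cyclohexa-2,4-dien-1-one F2, which is not isolated. Its intramolecular Michael addition (the established alkylative dearomatization–annulation of acylphloroglucinols) gives 14 together with the enantiomer of 14 F3. Allyl bromide then gives 15 together with the enantiomer of 15 F4. Preparative HPLC on amylose tris(3,5-dimethylphenylcarbamate) delivers 15, and the route resumes at step 8.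

**Step 6 (Mitsunobu etherification).** The basic betaine may trigger a premature racemic cascade of 12, and the phosphine may add to the enal. The fallback sets out from 8 and 10 and returns at 12; step 5 is then not needed. Diol 10 (3 equiv) is coupled with 8 under the same PPh3/DIAD conditions to give [3,4-bis(allyloxy)phenyl]{2,6-dihydroxy-4-{[2-(hydroxymethyl)-3-methylbut-2-en-1-yl]oxy}-3,5-bis(3-methylbut-2-en-1-yl)phenyl}methanone F5, which cannot enter the cascade. MnO2 in CH2Cl2 then unveils the enal under neutral conditions and gives 12.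

**Step 8 (homologation of a hindered aldehyde, then acid).** The acid hydrolysis may also cleave the vinylogous allyl ester or hydrate a prenyl group. The fallback sets out from 15 and returns at 17. A boron-Wittig olefination with CH2(Bpin)2 and lithium 2,2,6,6-tetramethylpiperidide (THF, −78 → 0 °C) gives (1S,5S,7S)-4-(allyloxy)-3-[3,4-bis(allyloxy)benzoyl]-8,8-dimethyl-1,5-bis(3-methylbut-2-en-1-yl)-7-[(E)-2-(4,4,5,5-tetramethyl-1,3,2-dioxaborolan-2-yl)ethenyl]bicyclo[3.3.1]non-3-ene-2,9-dione F6. NaBO3·4H2O in THF/H2O oxidises its carbon–boron bond to the enol, which tautomerizes to 17 without any acid.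

## Further compounds

F1 | step 7 | 2-(bromomethyl)-3-methylbut-2-enal | CC(C)=C(CBr)C=O
F2 | step 7 | racemic 2-[3,4-bis(allyloxy)benzoyl]-6-(2-formyl-3-methylbut-2-en-1-yl)-3,5-dihydroxy-4,6-bis(3-methylbut-2-en-1-yl)cyclohexa-2,4-dien-1-one | OC1=C(CC=C(C)C)C(O)=C(C(=O)c2ccc(OCC=C)c(OCC=C)c2)C(=O)C1(CC=C(C)C)CC(C=O)=C(C)C
F3 | step 7 | enantiomer of 14, (1R,5R,7S)-3-[3,4-bis(allyloxy)benzoyl]-4-hydroxy-8,8-dimethyl-1,5-bis(3-methylbut-2-en-1-yl)-2,9-dioxobicyclo[3.3.1]non-3-ene-7-carbaldehyde | O=C[C@H]1C[C@@]2(CC=C(C)C)C(=O)[C@](CC=C(C)C)(C(=O)C(C(=O)c3ccc(OCC=C)c(OCC=C)c3)=C2O)C1(C)C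
F4 | step 7 | enantiomer of 15, (1R,5R,7S)-4-(allyloxy)-3-[3,4-bis(allyloxy)benzoyl]-8,8-dimethyl-1,5-bis(3-methylbut-2-en-1-yl)-2,9-dioxobicyclo[3.3.1]non-3-ene-7-carbaldehyde | O=C[C@H]1C[C@@]2(CC=C(C)C)C(=O)[C@](CC=C(C)C)(C(=O)C(C(=O)c3ccc(OCC=C)c(OCC=C)c3)=C2OCC=C)C1(C)C
F5 | step 6 | [3,4-bis(allyloxy)phenyl]{2,6-dihydroxy-4-{[2-(hydroxymethyl)-3-methylbut-2-en-1-yl]oxy}-3,5-bis(3-methylbut-2-en-1-yl)phenyl}methanone | O=C(c1ccc(OCC=C)c(OCC=C)c1)c1c(O)c(CC=C(C)C)c(OCC(CO)=C(C)C)c(CC=C(C)C)c1O
F6 | step 8 | (1S,5S,7S)-4-(allyloxy)-3-[3,4-bis(allyloxy)benzoyl]-8,8-dimethyl-1,5-bis(3-methylbut-2-en-1-yl)-7-[(E)-2-(4,4,5,5-tetramethyl-1,3,2-dioxaborolan-2-yl)ethenyl]bicyclo[3.3.1]non-3-ene-2,9-dione | CC1(C)OB(OC1(C)C)/C=C/[C@@H]2C[C@]3(CC=C(C)C)C(=O)[C@@](CC=C(C)C)(C(=O)C(C(=O)c4ccc(OCC=C)c(OCC=C)c4)=C3OCC=C)C2(C)C
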